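**Assumptions (one line each)**
- The target has no stereocentres (it is achiral), so "single enantiomer" does not apply; nothing needs to be set or preserved.
- The SMILES shows the free hydrogen sulfate; the route produces the ammonium salt and protonates it by cation exchange at the end (the salt is the storable form).
- 5,7-Dihydroxychromone, 5-bromopyrogallol and 2,2,2-trichloroethyl chlorosulfate are taken as catalogue chemicals.

**Retrosynthetic overview**
1. Target ⇐ one-pot reductive unmasking of a fully protected flavone that already carries the 3'-sulfate as a 2,2,2-trichloroethyl (TCE) sulfate diester, with 5,7-OBn and a 4',5'-diphenylmethylene ketal.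
2. Key disconnection is C2–C1': direct C2–H zincation of an intact 5,7-bis(benzyloxy)chromone, then Negishi coupling with the B-ring aryl bromide. This replaces the usual chalcone or Baker–Venkataraman construction.
3. B-ring: 5-bromopyrogallol is desymmetrised by diphenylmethylene ketal formation; the one remaining OH becomes the TCE sulfate before the coupling, so the sulfate position is fixed early.
4. Ring order: the A/C chromone rings are bought preformed. The only ring formed is the temporary 1,3-dioxole ketal (removed at the end), and the B ring is attached last.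

**Route**

Step 1
Reactants: 1, 5,7-dihydroxy-4H-chromen-4-one; 2, benzyl bromide
Product: 3, 5,7-bis(benzyloxy)-4H-chromen-4-one
Conditions: BnBr (2.5 equiv), K2CO3 (3 equiv), TBAI (cat.), DMF, 70 °C
Reagents that add atoms: benzyl bromide, BrCc1ccccc1
Why: Williamson etherification; the 7-OH reacts fast and the chelated 5-OH on heating, which removes acidic protons before the zinc amide step and uses a group cleaved later by hydrogenolysis; no stereocentre.

Step 2
Reactants: 4, 5-bromobenzene-1,2,3-triol; 5, dichlorodiphenylmethane
Product: 6, 6-bromo-2,2-diphenyl-1,3-benzodioxol-4-ol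
Conditions: Ph2CCl2 (1.2 equiv), Ph2O, 175 °C, 30 min, N2 sweep
Reagents that add atoms: dichlorodiphenylmethane, ClC(Cl)(c1ccccc1)c1ccccc1
Why: Catechol diphenylmethylene ketalisation (double O-alkylation by the gem-dichloride); only an adjacent OH pair can close the five-membered dioxole and both pairs are symmetry-equivalent, so exactly one terminal OH stays free; no stereocentre.

Step 3
Reactants: 6, 6-bromo-2,2-diphenyl-1,3-benzodioxol-4-ol; 7, 2,2,2-trichloroethyl chlorosulfate
Product: 8, 6-bromo-2,2-diphenyl-1,3-benzodioxol-4-yl 2,2,2-trichloroethyl sulfate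
Conditions: Cl3CCH2OSO2Cl (1.2 equiv), Et3N (1.5 equiv), DMAP (1 equiv), THF, 0 °C to rt
Reagents that add atoms: 2,2,2-trichloroethyl chlorosulfate, ClS(=O)(=O)OCC(Cl)(Cl)Cl
Why: DMAP-mediated O-sulfurylation of the single free phenol (substitution at sulfur) gives a neutral, chromatographable sulfate diester that masks the sulfate for the organometallic step; no stereocentre.

Step 4
Reactants: 3, 5,7-bis(benzyloxy)-4H-chromen-4-one; 8, 6-bromo-2,2-diphenyl-1,3-benzodioxol-4-yl 2,2,2-trichloroethyl sulfate
Product: 9, 5,7-bis(benzyloxy)-2-[2,2-diphenyl-7-{[(2,2,2-trichloroethoxy)sulfonyl]oxy}-1,3-benzodioxol-5-yl]-4H-chromen-4-one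
Conditions: 3 (1.3 equiv), TMP2Zn·2MgCl2·2LiCl (0.62 equiv, from TMPMgCl·LiCl + 0.5 ZnCl2), THF, −30 °C, 1 h; then 8 (1.0 equiv), Pd(OAc)2 (3 mol%), SPhos (6 mol%), THF, 25 to 40 °C
Reagents that add atoms: none
Why: Lewis-acid-triggered directed C–H zincation followed by Negishi cross-coupling; MgCl2 coordination to the C4 carbonyl makes C2–H the most acidic site (the Lewis-acid-free base TMPZnCl·LiCl would favour C3), the bis(chromon-2-yl)zinc does not ring-open, and the amide is kept substoichiometric so none is left to attack the TCE ester; Pd/SPhos inserts into Ar–Br much faster than into the hindered CCl3 group; no stereocentre.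

Step 5
Reactants: 9, the protected flavone from Step 4
Product: 10, tricetin 3'-sulfate, i.e. 5-(5,7-dihydroxy-4-oxo-4H-chromen-2-yl)-2,3-dihydroxyphenyl hydrogen sulfate
Conditions: 10% Pd/C, HCO2NH4 (10 equiv), MeOH–THF, rt; then H2 (1 atm), rt; filter; Dowex 50W (H+), 0 °C; lyophilise
Reagents that add atoms: none
Why: Reductive dechlorination and β-elimination removes the TCE group to leave the aryl sulfate monoanion, while hydrogenolysis cleaves both benzyl ethers and the benzylic diphenylmethylene ketal; the sulfate monoester is inert to hydrogenolysis in the formate-buffered medium and the conjugated flavone C2=C3 bond is kept by working at rt; no stereocentre.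

**Compound list**
1 | 5,7-dihydroxy-4H-chromen-4-one | O=c1ccoc2cc(O)cc(O)c12 | starting material
2 | benzyl bromide | BrCc1ccccc1 | starting material
3 | 5,7-bis(benzyloxy)-4H-chromen-4-one | O=c1ccoc2cc(OCc3ccccc3)cc(OCc3ccccc3)c12 | intermediate
4 | 5-bromobenzene-1,2,3-triol (5-bromopyrogallol) | Oc1cc(Br)cc(O)c1O | starting material
5 | dichlorodiphenylmethane | ClC(Cl)(c1ccccc1)c1ccccc1 | starting material
6 | 6-bromo-2,2-diphenyl-1,3-benzodioxol-4-ol | Oc1cc(Br)cc2OC(c3ccccc3)(c3ccccc3)Oc12 | intermediate
7 | 2,2,2-trichloroethyl chlorosulfate | ClS(=O)(=O)OCC(Cl)(Cl)Cl | starting material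
8 | 6-bromo-2,2-diphenyl-1,3-benzodioxol-4-yl 2,2,2-trichloroethyl sulfate | ClC(Cl)(Cl)COS(=O)(=O)Oc1cc(Br)cc2OC(c3ccccc3)(c3ccccc3)Oc12 | intermediate
9 | 5,7-bis(benzyloxy)-2-[2,2-diphenyl-7-{[(2,2,2-trichloroethoxy)sulfonyl]oxy}-1,3-benzodioxol-5-yl]-4H-chromen-4-one | O=c1cc(-c2cc(OS(=O)(=O)OCC(Cl)(Cl)Cl)c3OC(c4ccccc4)(c4ccccc4)Oc3c2)oc2cc(OCc3ccccc3)cc(OCc3ccccc3)c12 | intermediate
10 | tricetin 3'-sulfate (achiral) | O=c1cc(-c2cc(O)c(O)c(OS(=O)(=O)O)c2)oc2cc(O)cc(O)c12 | target

**Totals**
- Total step count: 5
- Longest linear sequence: 4 steps (4 → 6 → 8 → 9 → 10)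

**Three steps most likely to fail, with fallbacks**
1. Step 4 (C2–H zincation/Negishi). Risks are C3 instead of C2 metalation on the 5-alkoxy chromone, and Pd(0) attacking the CCl3 group, which would consume the organozinc. Fallback: form the C2–C1' bond by Pd(II)-catalysed conjugate addition of the B-ring arylboronic ester (Miyaura borylation of the bromide) to chromone 3 to give the flavanone, then dehydrogenate with DDQ or I2/DMSO.
2. Step 5 (one-pot unmasking). Risks are over-reduction of C2=C3 to the flavanone under transfer hydrogenation, partial hydrodechlorination to a non-cleavable chloroethyl sulfate, and sulfate loss on acidification. Fallback: drop the masked sulfate and carry the lone B-ring OH as a TBS ether through the coupling, then TBAF, sulfate that single free phenol with SO3·NMe3, and finish with plain H2/Pd–C debenzylation of the sulfate salt.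
3. Step 2 (thermal ketal desymmetrisation). Risks are C-alkylation or oligomeric ketals on the electron-rich bromopyrogallol. Fallback: differentiate the oxygens by oxidation level instead, from 5-bromo-2-hydroxy-3-methoxybenzaldehyde: BBr3 demethylation, bis-benzylation, then Dakin oxidation (mCPBA; K2CO3/MeOH) to 5-bromo-2,3-bis(benzyloxy)phenol, which enters Step 3 unchanged.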